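## The problem

Compound 19 is a macrocyclic bis(bibenzyl): four benzene rings closed into a 20-membered ring by two diaryl ether oxygens (ring A–O–ring B and ring C–O–ring D) and two CH2CH2 bridges (ring B–ring C and ring D–ring A). Rings A and C are spanned para, rings B and D meta. There is no stereocentre, so the task is the 1,2,4-pattern of the two oxygenated rings and the closure of the large ring. In ring A the OH is next to the aryloxy oxygen and the CH2 is para to that aryloxy oxygen, whereas in ring D the OH is next to the aryloxy oxygen and the CH2 is para to the OH. Each of these rings is a catechol with one free hydroxyl and one aryl ether, so four oxygens must be told apart and two unactivated diaryl ethers must be formed. The electron-rich phenols are prone to oxidation and are best revealed last; in a route through non-aromatic ring A intermediates, an α-aryloxy enone and an activated ester must also be kept from strong base and strong reductants. The enabling feature is in ring A: the carbon bearing OH, its neighbour bearing the aryloxy group and the carbon bearing CH2 are C1, C2 and C5 of a 2-aryloxy-5-alkylcyclohexanone, and C5 is the β-carbon of the corresponding enone. The CH2–ring A bond can therefore be made by adding an alkyl radical to an enone, and ring A can be aromatized afterwards with its oxygen pattern already fixed.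

## Retrosynthesis

**19 to 18.** The ring D O–CH3 bond is cut last. Ring D carries its oxygen as a methyl ether from the first building block, while the ring A hydroxyl is a ketone until late, so the two phenols are differentiated by oxidation state and need only one protecting group. The forward step must cleave an alkyl aryl ether and leave two diaryl ethers, which have no sp3 carbon for bromide to attack.

**18 to 16 (through 17).** Ring A is taken back to the cyclohexanone 16. This adds hydrogens and does not simplify the skeleton, but it turns an inert aryl–CH2 bond into a bond β to a carbonyl. The forward reaction is a catalytic dehydrogenation of a cyclohexanone to a phenol; the carbonyl carbon fixes where the OH appears and the α-carbon keeps its aryl ether.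

**16 to 15.** The bond between the bridge CH2 and C5 of the cyclohexanone is cut; this is the ring-opening disconnection. Its neighbours are weaker: cutting either diaryl ether would require an Ullmann-type macro-etherification at an unactivated, ortho-substituted position, and cutting the middle of a CH2CH2 bridge (Wittig or McMurry closure) needs two carbonyl-level handles and a later reduction. The chosen cut needs one carboxylic acid and one enone. Precursor 15 is an open chain of three arenes and a cyclohexenone, carrying the acid as its N-acyloxyphthalimide. The forward step must generate a primary radical without reducing the enone or the α-aryloxy ketone, and ring closure must outrun hydrogen-atom quenching.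

**15 to 14 to 13.** The activated ester is traced to the acid 14 and this to the tert-butyl ester 13. A tert-butyl ester is chosen because it is cleaved by acid; saponification would expose the α-aryloxy enone to hydroxide.

**13 to 9 and 12.** The bond between the ring B oxygen and the α'-carbon of the enone is cut. Alkylating the phenol with a 6-halocyclohex-2-enone would need base, under which such halides lose HX and aromatize. A rhodium carbenoid O–H insertion of 6-diazocyclohex-2-en-1-one 12 forms the same bond under neutral conditions. Reagent 12 comes from cyclohex-2-en-1-one 10 by deacylative diazo transfer through 11, so all six carbons of ring A are bought as one commercial ring.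

**9 to 8 to 5 and 7.** The ring B–ring C bridge is cut as a stilbene C=C. One Wittig reaction joins aldehyde 5 to the phosphonium salt 7 (from 3-hydroxybenzyl alcohol 6), and one hydrogenation saturates both the stilbene and the cinnamate in 8. No protecting group is needed on the ring B phenol.

**5 to 3 and 4; 3 to 1 and 2.** The ring C–O–ring D ether is cut next to ring C, where the para-formyl group of 4-fluorobenzaldehyde 4 makes nucleophilic aromatic substitution easy and then serves as the Wittig handle. Phenol 3 is isovanillin 1 extended by a stabilized Wittig reagent 2, which installs the three-carbon acid chain already as its tert-butyl ester.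

## Roads not taken

**Alternative 1:** Ring C would be built in the ring-closing step. The cut removes two C–C bonds of ring C and leads to the seco diene–ynone A1, with a 2-aryloxybuta-1,3-diene on the ring D oxygen and a terminal ynone on the ring B benzylic carbon. Heating A1 at high dilution would give, by intramolecular [4+2] cycloaddition, the macrocyclic cyclohexa-1,4-diene ketone A2, closing the six-membered and the 20-membered ring together.
- Merits: two C–C bonds and two rings form without reagents, and the 2-oxygenated diene and polarized ynone should give the para adduct. The 1,4-diene is one mild oxidation from the arene, which is easier than the double dehydrogenation the chosen plan needs; in this respect Alternative 1 is the better design.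
- Weak points: A1 combines an acid-labile, polymerizable 2-aryloxydiene, for which there is no routine preparation from a phenol, with a terminal ynone. The cycloaddition is of the bridged kind (tether on diene C2), so the chain must fold across the forming ring, and intermolecular cycloaddition would compete. A2 carries an extra benzylic ketone that must be removed, and the ring A–O–ring B ether of A1 still needs a CuI-mediated Ullmann coupling.
- Comparison: the chosen plan forms only one C–C bond in its key step. Against that, each functional group of its precursor comes from one standard operation and no deoxygenation follows ring closure.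

**Alternative 2:** The cut is the bond between the ring C oxygen and the ring D carbon ortho to the ring D hydroxyl. The seco bis-phenol A3 carries ring D as a 2,6-dibromophenol and ring C as a 2,6-dichlorophenol. Anodic oxidation of the more easily oxidized dibromophenol, attack of the dichlorophenol oxygen on a brominated ortho carbon and reduction with Zn in acetic acid would give the trihalogenated macrocyclic ether A4.
- Merits: every intermediate is aromatic and robust, the halogens dictate which phenol is oxidized and where the ether forms, and no aromatization is needed. On the stability of intermediates this road is better than the chosen one.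
- Weak points: four halogens must be installed and three removed, both methyl ethers still need cleavage, and phenol oxidations of this kind tend to pair molecules intermolecularly, so the macrocyclic mode must compete with dimer formation. The guaiacol-type ring A is a second oxidizable site, and the ring A–O–ring B ether again has to come from an Ullmann coupling.
- Comparison: the chosen plan pays with a redox detour on ring A. In return it uses no auxiliary halogens, forms both diaryl ethers under mild conditions (aromatic substitution and O–H insertion) and closes the ring through a carbon radical that does not depend on the oxidation potentials of the arenes.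

**Alternative 3:** The cut is the bond between the ring A oxygen and the ring B carbon, reached by ring contraction. The 21-membered macrolactone A5 (ring B benzoate of the ring A phenol) would lose CO under Ni(cod)2 (zerovalent nickel) with a bisphosphine to give the target dimethyl ether A6, one demethylation from 19.
- Merits: macrolactonization of a phenol with a benzoic acid is among the most dependable large-ring closures, the C–O bond formation is intramolecular by construction, and the endgame is the shortest of all four plans. On step count this road would win.
- Weak points: decarbonylative ether formation from aryl esters is established mainly for azine or otherwise electron-poor acyl partners. A plain meta-alkylbenzoate of an electron-rich, ortho-methoxylated phenol lies outside that range. Oxidative addition into the acyl C–O bond, loss of strongly bound CO and aryl–oxygen reductive elimination would all be asked of an unactivated substrate inside a contracting macrocycle.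
- Comparison: the chosen plan is longer after ring closure (aromatization and demethylation) and carries a dearomatized ring. Its key step, however, belongs to a reaction class with broad precedent for unactivated primary radicals and simple enones, whereas A5 to A6 would require extending a method beyond its demonstrated substrates.

Key step: step 10

Remark: compounds 13, 14, 15 and 17 are racemic and 16 is a racemic cis/trans mixture. Both sp3 centres vanish in step 11, so these SMILES carry no configuration. Compound 8 is an E/Z mixture at the stilbene bond and is hydrogenated directly.

Remark: isovanillin, tert-butyl (triphenylphosphoranylidene)acetate, 4-fluorobenzaldehyde, 3-hydroxybenzyl alcohol and cyclohex-2-en-1-one are taken as commercial.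

## Route

Step 1
Reactants: 1 isovanillin (3-hydroxy-4-methoxybenzaldehyde); 2 tert-butyl (triphenylphosphoranylidene)acetate
Product: 3 tert-butyl (E)-3-(3-hydroxy-4-methoxyphenyl)prop-2-enoate
Conditions: toluene, 90 °C
Reagents that add atoms: none
Why: Wittig olefination with a stabilized ylide, which is E-selective and tolerates the free phenol; it installs the three-carbon acid chain directly as the acid-labile tert-butyl ester.

Step 2
Reactants: 3 tert-butyl (E)-3-(3-hydroxy-4-methoxyphenyl)prop-2-enoate; 4 4-fluorobenzaldehyde
Product: 5 tert-butyl (E)-3-[3-(4-formylphenoxy)-4-methoxyphenyl]prop-2-enoate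
Conditions: K2CO3, DMF, 120 °C
Reagents that add atoms: none
Why: Nucleophilic aromatic substitution of a fluoride activated by the para-formyl group forms the ring C–O–ring D ether; the tert-butyl ester is inert to carbonate in dry DMF.

Step 3
Reactants: 6 3-hydroxybenzyl alcohol
Product: 7 (3-hydroxybenzyl)triphenylphosphonium bromide
Conditions: PPh3·HBr, MeCN, reflux
Reagents that add atoms: triphenylphosphine hydrobromide, SMILES Br.c1ccc(cc1)P(c1ccccc1)c1ccccc1
Why: Direct conversion of a benzylic alcohol to its phosphonium salt: HBr activates the benzylic C–O bond and triphenylphosphine substitutes at that carbon, while the phenol does not react.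

Step 4
Reactants: 5 tert-butyl (E)-3-[3-(4-formylphenoxy)-4-methoxyphenyl]prop-2-enoate; 7 (3-hydroxybenzyl)triphenylphosphonium bromide
Product: 8 tert-butyl (E)-3-(3-{4-[2-(3-hydroxyphenyl)ethenyl]phenoxy}-4-methoxyphenyl)prop-2-enoate (E/Z mixture at the stilbene bond)
Conditions: K2CO3 (3 equiv), 18-crown-6 (cat.), CH2Cl2, reflux
Reagents that add atoms: none
Why: Wittig olefination with a semi-stabilized benzylic ylide generated in the presence of the aldehyde; the meta-phenoxide is not conjugated with the ylide carbon, so the ylide stays reactive, and the alkene geometry is irrelevant because the bond is hydrogenated next.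

Step 5
Reactants: 8 tert-butyl (E)-3-(3-{4-[2-(3-hydroxyphenyl)ethenyl]phenoxy}-4-methoxyphenyl)prop-2-enoate
Product: 9 tert-butyl 3-(3-{4-[2-(3-hydroxyphenyl)ethyl]phenoxy}-4-methoxyphenyl)propanoate
Conditions: H2 (1 atm), Pd/C, EtOAc, rt
Reagents that add atoms: none
Why: Heterogeneous catalytic hydrogenation saturates the stilbene and the cinnamate together, creating the ring B–ring C bridge and the propanoate chain; diaryl ethers, the phenol and the tert-butyl ester are unaffected.

Step 6
Reactants: 10 cyclohex-2-en-1-one
Product: 12 6-diazocyclohex-2-en-1-one, via 6-(trifluoroacetyl)cyclohex-2-en-1-one 11 (not isolated)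
Conditions: LiN(SiMe3)2, THF, −78 °C; CF3CO2CH2CF3; then MeSO2N3, Et3N, H2O, MeCN, rt
Reagents that add atoms: 2,2,2-trifluoroethyl trifluoroacetate, SMILES O=C(OCC(F)(F)F)C(F)(F)F (trifluoroacetyl group of 11 only); methanesulfonyl azide, SMILES CS(=O)(=O)N=[N+]=[N-]
Why: Detrifluoroacetylative diazo transfer: kinetic α'-deprotonation of the enone and C-trifluoroacetylation give the activated diketone 11, to which the sulfonyl azide transfers N2 with loss of the trifluoroacetyl group; this is the established way to α'-diazo enones, where direct diazo transfer fails.

Step 7
Reactants: 9 tert-butyl 3-(3-{4-[2-(3-hydroxyphenyl)ethyl]phenoxy}-4-methoxyphenyl)propanoate; 12 6-diazocyclohex-2-en-1-one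
Product: 13 tert-butyl 3-[4-methoxy-3-(4-{2-[3-(2-oxocyclohex-3-en-1-yloxy)phenyl]ethyl}phenoxy)phenyl]propanoate (racemic)
Conditions: Rh2(OAc)4 (2 mol%), CH2Cl2, rt, slow addition of 12 (1.5 equiv)
Reagents that add atoms: none
Why: Rhodium carbenoid O–H insertion of an α-diazo ketone into a phenol (oxonium ylide, then proton shift) forms the ring A–O–ring B bond under neutral conditions; slow addition keeps the carbenoid concentration low so that capture by the phenol competes with the 1,2-hydride shift, and the new stereocentre is racemic and later erased.

Step 8
Reactants: 13 tert-butyl 3-[4-methoxy-3-(4-{2-[3-(2-oxocyclohex-3-en-1-yloxy)phenyl]ethyl}phenoxy)phenyl]propanoate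
Product: 14 3-[4-methoxy-3-(4-{2-[3-(2-oxocyclohex-3-en-1-yloxy)phenyl]ethyl}phenoxy)phenyl]propanoic acid (racemic)
Conditions: CF3CO2H, CH2Cl2, 0 °C to rt
Reagents that add atoms: none
Why: Acidolysis of the tert-butyl ester by alkyl–oxygen cleavage with loss of 2-methylpropene; the α-aryloxy enone has no acid-labile bond and is spared the hydroxide that a saponification would require.

Step 9
Reactants: 14 3-[4-methoxy-3-(4-{2-[3-(2-oxocyclohex-3-en-1-yloxy)phenyl]ethyl}phenoxy)phenyl]propanoic acid
Product: 15 1,3-dioxoisoindolin-2-yl 3-[4-methoxy-3-(4-{2-[3-(2-oxocyclohex-3-en-1-yloxy)phenyl]ethyl}phenoxy)phenyl]propanoate (racemic)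
Conditions: N-hydroxyphthalimide, i-PrN=C=N-i-Pr, DMAP (cat.), CH2Cl2, rt
Reagents that add atoms: N-hydroxyphthalimide, SMILES O=C1c2ccccc2C(=O)N1O
Why: Carbodiimide-mediated (Steglich-type) esterification of the acid with the acidic N–OH group gives the redox-active ester; no base stronger than DMAP is present, so the enone is not enolized.

Step 10
Reactants: 15 1,3-dioxoisoindolin-2-yl 3-[4-methoxy-3-(4-{2-[3-(2-oxocyclohex-3-en-1-yloxy)phenyl]ethyl}phenoxy)phenyl]propanoate
Product: 16 macrocyclic 2-aryloxy-5-alkylcyclohexanone: the ring D methyl ether of 19 in which ring A is a cyclohexanone with C=O at the later phenol carbon, the ring B oxygen on C2 and the bridge CH2 on C5 (racemic cis/trans mixture)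
Conditions: Ru(bpy)3(PF6)2 (2 mol%), Hantzsch ester (1.5 equiv, in portions), i-Pr2NEt (2 equiv), CH2Cl2 (1 mM), blue LEDs, rt
Reagents that add atoms: none
Why: Excited Ru(bpy)3(PF6)2 (divalent ruthenium) is quenched reductively by the amine or the dihydropyridine to monovalent ruthenium, which transfers one electron to the phthalimide ester; N–O cleavage and loss of CO2 release the primary 2-arylethyl radical. This nucleophilic radical adds to C3, the β-carbon of the 6-aryloxycyclohex-2-enone (C5 of the product ketone), and the resulting electrophilic α-keto radical is reduced by hydrogen-atom transfer from the Hantzsch ester or by electron transfer and protonation. The closest known reaction type is the reductive photoredox decarboxylative Giese addition of N-acyloxyphthalimides to enones, together with high-dilution radical macrocyclizations of functionalized chains onto enones. The 20-membered ring closes by attack on the enone carbon remote from the carbonyl, so that a sixteen-atom tether spans the cyclohexanone from C2 to C5. At this ring size there is no stereoelectronic preference, and regiochemistry rests on polarity: only C3 is electrophilic and only attack there gives a stabilized radical. The new stereocentre at C5 forms without control relative to the aryloxy-bearing C2, and none is needed because both centres become sp2 in step 11. Chemoselective electron transfer is secured because monovalent ruthenium is reducing enough for the phthalimide ester but not for the enone or the α-aryloxy ketone, so the C–O bond is not cleaved. Cyclization must also outrun hydrogen-atom quenching and intermolecular addition, which the 1 mM concentration and the portionwise dosing of the dihydropyridine are meant to ensure.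

Step 11
Reactants: 16 macrocyclic 2-aryloxy-5-alkylcyclohexanone
Product: 18 ring D methyl ether of 19 (ring A phenol free), via macrocyclic cyclohex-2-enone 17 (not isolated)
Conditions: Pd(O2CCF3)2 (5 mol%), 2-(dimethylamino)pyridine (10 mol%), TsOH·H2O (20 mol%), O2 (1 atm), DMSO, 80 °C
Reagents that add atoms: none
Why: Aerobic palladium-catalysed dehydrogenation of a cyclohexanone to a phenol: a divalent palladium enolate undergoes β-hydride elimination to enone 17, a second such sequence on the aryloxy side gives a dienone that tautomerizes to the phenol, and O2 reoxidizes zerovalent palladium; both diastereomers of 16 converge and the two stereocentres are erased.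

Step 12
Reactants: 18 ring D methyl ether of 19
Product: 19 target macrocycle CNP0329842.0
Conditions: BBr3 (3 equiv), CH2Cl2, −78 to 0 °C; then H2O
Reagents that add atoms: none
Why: Lewis-acid demethylation of an aryl methyl ether (boron coordination, then bromide attack on the methyl carbon); the diaryl ethers have no sp3 carbon and are not cleaved.

## Compound list

1 | isovanillin (3-hydroxy-4-methoxybenzaldehyde) | COc1ccc(C=O)cc1O | starting material
2 | tert-butyl (triphenylphosphoranylidene)acetate | CC(C)(C)OC(=O)C=P(c1ccccc1)(c1ccccc1)c1ccccc1 | starting material
3 | tert-butyl (E)-3-(3-hydroxy-4-methoxyphenyl)prop-2-enoate | COc1ccc(/C=C/C(=O)OC(C)(C)C)cc1O | intermediate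
4 | 4-fluorobenzaldehyde | O=Cc1ccc(F)cc1 | starting material
5 | tert-butyl (E)-3-[3-(4-formylphenoxy)-4-methoxyphenyl]prop-2-enoate | COc1ccc(/C=C/C(=O)OC(C)(C)C)cc1Oc1ccc(C=O)cc1 | intermediate
6 | 3-hydroxybenzyl alcohol | OCc1cccc(O)c1 | starting material
7 | (3-hydroxybenzyl)triphenylphosphonium bromide | [Br-].Oc1cccc(C[P+](c2ccccc2)(c2ccccc2)c2ccccc2)c1 | intermediate
8 | tert-butyl (E)-3-(3-{4-[2-(3-hydroxyphenyl)ethenyl]phenoxy}-4-methoxyphenyl)prop-2-enoate, E/Z mixture at the stilbene bond | COc1ccc(/C=C/C(=O)OC(C)(C)C)cc1Oc1ccc(C=Cc2cccc(O)c2)cc1 | intermediate
9 | tert-butyl 3-(3-{4-[2-(3-hydroxyphenyl)ethyl]phenoxy}-4-methoxyphenyl)propanoate | COc1ccc(CCC(=O)OC(C)(C)C)cc1Oc1ccc(CCc2cccc(O)c2)cc1 | intermediate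
10 | cyclohex-2-en-1-one | O=C1C=CCCC1 | starting material
11 | 6-(trifluoroacetyl)cyclohex-2-en-1-one | O=C1C=CCCC1C(=O)C(F)(F)F | intermediate (not isolated)
12 | 6-diazocyclohex-2-en-1-one | [N-]=[N+]=C1CCC=CC1=O | intermediate
13 | tert-butyl 3-[4-methoxy-3-(4-{2-[3-(2-oxocyclohex-3-en-1-yloxy)phenyl]ethyl}phenoxy)phenyl]propanoate, racemic | COc1ccc(CCC(=O)OC(C)(C)C)cc1Oc1ccc(CCc2cccc(OC3CCC=CC3=O)c2)cc1 | intermediate
14 | 3-[4-methoxy-3-(4-{2-[3-(2-oxocyclohex-3-en-1-yloxy)phenyl]ethyl}phenoxy)phenyl]propanoic acid, racemic | COc1ccc(CCC(=O)O)cc1Oc1ccc(CCc2cccc(OC3CCC=CC3=O)c2)cc1 | intermediate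
15 | 1,3-dioxoisoindolin-2-yl 3-[4-methoxy-3-(4-{2-[3-(2-oxocyclohex-3-en-1-yloxy)phenyl]ethyl}phenoxy)phenyl]propanoate, racemic | O=C(CCc1ccc(OC)c(c1)Oc1ccc(CCc2cccc(OC3CCC=CC3=O)c2)cc1)ON1C(=O)c2ccccc2C1=O | intermediate (precursor of the key step)
16 | macrocyclic 2-aryloxy-5-alkylcyclohexanone (ring D methyl ether of 19 with ring A as cyclohexanone), racemic cis/trans mixture | O=C1CC2CCC1Oc1cccc(c1)CCc1ccc(cc1)Oc1cc(ccc1OC)CC2 | intermediate (product of the key step)
17 | macrocyclic cyclohex-2-enone (C=C between the α-CH and the bridge-bearing carbon of 16), racemic | O=C1C=C2CCC1Oc1cccc(c1)CCc1ccc(cc1)Oc1cc(ccc1OC)CC2 | intermediate (not isolated)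
18 | ring D methyl ether of 19 (ring A phenol free) | Oc1cc2ccc1Oc1cccc(c1)CCc1ccc(cc1)Oc1cc(ccc1OC)CC2 | intermediate
19 | CNP0329842.0, macrocyclic bis(bibenzyl) diphenol | Oc1cc2ccc1Oc1cccc(c1)CCc1ccc(cc1)Oc1cc(ccc1O)CC2 | target

## Step count and risks

Total: 12 steps. Longest linear sequence: 10 steps (1, 2, 4, 5, 7, 8, 9, 10, 11, 12); steps 3 and 6 prepare the two side reagents.

**Step 10 (key step).** The most likely failure is premature hydrogen-atom transfer to the primary radical before the slow closure of a 20-membered ring onto a 1,2-disubstituted enone. Intermolecular addition leading to oligomers is the second risk. The fallback replaces the photoredox reduction by a chain process in which the hydride concentration is set independently of radical generation. It sets out from 15: visible-light iododecarboxylation (LiI, catalytic PPh3, blue LEDs, acetone) would give the primary iodide 6-[3-(2-{4-[5-(2-iodoethyl)-2-methoxyphenoxy]phenyl}ethyl)phenoxy]cyclohex-2-en-1-one F1. Syringe-pump addition of (Me3Si)3SiH and azobisisobutyronitrile to F1 in refluxing benzene at high dilution would then effect the macrocyclic radical addition. This comes back to the route at 16.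

**Step 7.** The rhodium carbenoid may undergo 1,2-hydride shift (aromatizing the reagent to phenol) faster than it is captured by the hindered phenol, or it may attack the electron-rich arenes. The fallback builds the aryloxy enone without a carbenoid and sets out from 9. O-Alkylation with 2-chlorocyclohexanone (K2CO3, KI, acetone, reflux) would give tert-butyl 3-[4-methoxy-3-(4-{2-[3-(2-oxocyclohexyloxy)phenyl]ethyl}phenoxy)phenyl]propanoate F2. Kinetic enolization at the unsubstituted α-methylene (LiN(i-Pr)2, Me3SiCl, THF, −78 °C) would give the silyl enol ether tert-butyl 3-{4-methoxy-3-[4-(2-{3-[2-(trimethylsilyloxy)cyclohex-2-en-1-yloxy]phenyl}ethyl)phenoxy]phenyl}propanoate F3. Saegusa–Ito oxidation of F3 (Pd(OAc)2, MeCN, rt) would place the double bond away from the aryloxy carbon. This comes back to the route at 13.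

**Step 11.** The dehydrogenation may stall at the enone stage, the catalyst may deactivate in the presence of the macrocyclic polyether, or the acid co-catalyst may promote cyclodehydration of the α-aryloxy ketone onto ring B. The fallback is stepwise and acid-free, and sets out from 16. Kinetic enolization toward the α-methylene (LiN(i-Pr)2, Me3SiCl, THF, −78 °C) would give the trimethylsilyl enol ether of 16 F4, which Pd(OAc)2 in MeCN would oxidize to enone 17. α'-Deprotonation of 17 under the same conditions would give the cross-conjugated 2-(trimethylsilyloxy)diene of 17 F5. A second Saegusa–Ito oxidation of F5 would give the dienone, which tautomerizes. This comes back to the route at 18.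

## Further compounds

F1 | step 10 | 6-[3-(2-{4-[5-(2-iodoethyl)-2-methoxyphenoxy]phenyl}ethyl)phenoxy]cyclohex-2-en-1-one, racemic | ICCc1ccc(OC)c(c1)Oc1ccc(CCc2cccc(OC3CCC=CC3=O)c2)cc1
F2 | step 7 | tert-butyl 3-[4-methoxy-3-(4-{2-[3-(2-oxocyclohexyloxy)phenyl]ethyl}phenoxy)phenyl]propanoate, racemic | COc1ccc(CCC(=O)OC(C)(C)C)cc1Oc1ccc(CCc2cccc(OC3CCCCC3=O)c2)cc1
F3 | step 7 | tert-butyl 3-{4-methoxy-3-[4-(2-{3-[2-(trimethylsilyloxy)cyclohex-2-en-1-yloxy]phenyl}ethyl)phenoxy]phenyl}propanoate, racemic | COc1ccc(CCC(=O)OC(C)(C)C)cc1Oc1ccc(CCc2cccc(OC3CCCC=C3O[Si](C)(C)C)c2)cc1
F4 | step 11 | trimethylsilyl enol ether of 16 (C=C between the carbonyl carbon and the α-CH), mixture of isomers | C[Si](C)(C)OC1=CC2CCC1Oc1cccc(c1)CCc1ccc(cc1)Oc1cc(ccc1OC)CC2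
F5 | step 11 | 2-(trimethylsilyloxy)diene from 17 (C=C to the aryloxy carbon and C=C to the bridge-bearing carbon) | C[Si](C)(C)OC1=C2CCC(=C1)CCc1ccc(OC)c(c1)Oc1ccc(CCc3cccc(O2)c3)cc1
A1 | alternative 1 | 1-[3-(4-{2-[3-(buta-1,3-dien-2-yloxy)-4-methoxyphenyl]ethyl}-2-methoxyphenoxy)phenyl]but-3-yn-2-one | COc1cc(CCc2ccc(OC)c(OC(=C)C=C)c2)ccc1Oc1cccc(CC(=O)C#C)c1
A2 | alternative 1 | macrocyclic cyclohexa-1,4-diene ketone | COc1cc2ccc1Oc1cccc(c1)CC(=O)C1=CCC(=CC1)Oc1cc(ccc1OC)CC2
A3 | alternative 2 | 2,6-dibromo-4-{2-[4-(3-{2-(3,5-dichloro-4-hydroxyphenyl)ethyl}phenoxy)-3-methoxyphenyl]ethyl}phenol | COc1cc(CCc2cc(Br)c(O)c(Br)c2)ccc1Oc1cccc(CCc2cc(Cl)c(O)c(Cl)c2)c1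
A4 | alternative 2 | trihalogenated macrocyclic ether | COc1cc2ccc1Oc1cccc(c1)CCc1cc(Cl)c(c(Cl)c1)Oc1cc(cc(Br)c1O)CC2
A5 | alternative 3 | 21-membered macrolactone (ring B benzoate of the ring A phenol) | COc1cc2ccc1OC(=O)c1cccc(c1)CCc1ccc(cc1)Oc1cc(ccc1OC)CC2
A6 | alternative 3 | dimethyl ether of 19 | COc1cc2ccc1Oc1cccc(c1)CCc1ccc(cc1)Oc1cc(ccc1OC)CC2
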